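**Retrosynthetic overview**
- Last operations: global desilylation, and before it the C5–C6 oxirane, the only ring of the target and the only ring formed in the route (reagent-controlled Shi epoxidation, step 14).
- C10–C11 (syn boron aldol with a dithiane-masked 3-oxopentanal) and C7–C8 (anti boron aldol with a dienal) both start from one symmetric ketone, 1,5-bis(silyloxy)pentan-3-one.
- Key step: that ketone's carbonyl carbon C9 is introduced as a carbonyl dianion. Lithiated 2-silyl-1,3-dithiane opens two oxiranes in one flask, relayed by a Brook rearrangement, making C9–C10 and C8–C9.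
- C13 is likewise an acyl anion: 1,3-dithiane + EtI + oxirane makes C13–C14 and C12–C13. The dienal comes from (R)-Roche ester by two Wittig reactions.
- Ring order: the two 1,3-dithiane rings are bought and hydrolysed (steps 2 and 13); the oxirane is closed last (step 14).

**Assumptions**
- Locants C1–C15 follow the target SMILES from left to right; C8′ and C10′ are the hydroxymethyl carbons. The target is treated as the open-chain form drawn.
- The menthone-derived chloroborane is used as the enantiomer that delivers attack on the si face of the enal (menthone is sold in both hands). The facial sense of (+)-Ipc2BOTf (re face of the aldehyde) is taken by analogy with diethyl ketone and is not certain. If it is reversed, its antipode is used (α-pinene is sold in both hands).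

**Step 1** (key step)
Reactants: 1 2-(tert-butyldimethylsilyl)-1,3-dithiane; 2 oxirane (2.4 equiv, two portions)
Product: 5 2,2-bis[2-(tert-butyldimethylsilyloxy)ethyl]-1,3-dithiane, via lithium alkoxide mono-adduct 3 (not isolated), via silyl-migrated bis-adduct lithium alkoxide 4 (not isolated)
Conditions: t-BuLi, Et2O, −78 → −45 °C; 2, −78 → −25 °C; then 2, HMPA/THF, −78 → 0 °C; TBSCl, 0 °C → rt
Reagents that add atoms: tert-butyldimethylsilyl chloride, CC(C)(C)[Si](C)(C)Cl
Why: Silyl-dithiane anion-relay (linchpin) coupling: the lithiated dithiane carbon, a reversed-polarity equivalent of the C9 carbonyl, opens oxirane (C9–C10), HMPA triggers a 1,4-Brook rearrangement that regenerates the dithiane anion for the second oxirane (C8–C9), and the alkoxide is capped in situ; no stereocentre is formed.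

**Step 2**
Reactants: 5 2,2-bis[2-(tert-butyldimethylsilyloxy)ethyl]-1,3-dithiane
Product: 6 1,5-bis(tert-butyldimethylsilyloxy)pentan-3-one
Conditions: MeI, CaCO3, MeCN/H2O 9:1, 45 °C
Reagents that add atoms: water, O
Why: S-methylation followed by hydrolysis of the dithioketal unmasks the C9 ketone under neutral conditions that spare the β-silyloxy groups.

**Step 3**
Reactants: 7 1,3-dithiane; 2 oxirane
Product: 9 2-(2-ethyl-1,3-dithian-2-yl)ethan-1-ol, via 2-ethyl-1,3-dithiane 8 (not isolated)
Conditions: n-BuLi, THF, −30 °C; EtI, −78 → 0 °C; n-BuLi, −20 °C; 2, −78 → 0 °C; H2O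
Reagents that add atoms: iodoethane, CCI
Why: One-flask Corey–Seebach double alkylation: the C13 acyl anion equivalent is ethylated (C13–C14) and then opens oxirane (C12–C13); no stereocentre.

**Step 4**
Reactants: 9 2-(2-ethyl-1,3-dithian-2-yl)ethan-1-ol
Product: 10 2-(2-ethyl-1,3-dithian-2-yl)acetaldehyde
Conditions: SO3·pyridine, DMSO, Et3N, CH2Cl2, 0 °C
Reagents that add atoms: none
Why: Parikh–Doering oxidation gives the aldehyde without oxidising the dithiane sulfur.

**Step 5**
Reactants: 11 methyl (R)-3-hydroxy-2-methylpropanoate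
Product: 12 methyl (R)-3-(tert-butyldimethylsilyloxy)-2-methylpropanoate
Conditions: TBSCl, imidazole, CH2Cl2, rt
Reagents that add atoms: tert-butyldimethylsilyl chloride, CC(C)(C)[Si](C)(C)Cl
Why: Standard silylation; the purchased stereocentre (future C4) is untouched.

**Step 6**
Reactants: 12 methyl (R)-3-(tert-butyldimethylsilyloxy)-2-methylpropanoate
Product: 13 (R)-3-(tert-butyldimethylsilyloxy)-2-methylpropanal
Conditions: i-Bu2AlH, CH2Cl2, −78 °C; aq. KNaC4H4O6
Reagents that add atoms: none
Why: Low-temperature half-reduction of the ester stops at the aluminium hemiacetal, giving the aldehyde without epimerisation.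

**Step 7**
Reactants: 13 (R)-3-(tert-butyldimethylsilyloxy)-2-methylpropanal
Product: 14 tert-butyldimethyl{[(2S,3Z)-2-methylpent-3-en-1-yl]oxy}silane
Conditions: EtPPh3Br, KN(SiMe3)2, THF, −78 °C → rt
Reagents that add atoms: ethyltriphenylphosphonium bromide, CC[P+](c1ccccc1)(c1ccccc1)c1ccccc1.[Br-]
Why: Salt-free Wittig reaction of a non-stabilised ylide gives the (Z)-alkene (C2=C3) under kinetic control, and the cold, non-nucleophilic base preserves the α-stereocentre.

**Step 8**
Reactants: 14 tert-butyldimethyl{[(2S,3Z)-2-methylpent-3-en-1-yl]oxy}silane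
Product: 15 (2S,3Z)-2-methylpent-3-en-1-ol
Conditions: Bu4NF, THF, 0 °C → rt
Reagents that add atoms: none
Why: Fluoride cleaves the primary silyl ether; the volatile alcohol is carried on as a solution.

**Step 9**
Reactants: 15 (2S,3Z)-2-methylpent-3-en-1-ol
Product: 17 (2E,4S,5Z)-2,4-dimethylhepta-2,5-dienal, via (2S,3Z)-2-methylpent-3-enal 16 (not isolated)
Conditions: 1,1,1-triacetoxy-1,1-dihydro-1,2-benziodoxol-3(1H)-one (Dess–Martin periodinane), pyridine, CH2Cl2, 0 °C; then Ph3P=C(CH3)CHO, 40 °C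
Reagents that add atoms: 2-(triphenylphosphoranylidene)propanal, CC(C=O)=P(c1ccccc1)(c1ccccc1)c1ccccc1
Why: Dess–Martin oxidation followed in the same flask by Wittig olefination with the stabilised formyl ylide gives the (E)-enal (C5=C6) under thermodynamic control, so the labile aldehyde 16 is never isolated.

**Step 10**
Reactants: 6 1,5-bis(tert-butyldimethylsilyloxy)pentan-3-one (1.5 equiv); 17 (2E,4S,5Z)-2,4-dimethylhepta-2,5-dienal
Product: 18 (4R,5S,6E,8S,9Z)-1-[(tert-butyldimethylsilyl)oxy]-4-{[(tert-butyldimethylsilyl)oxy]methyl}-5-hydroxy-6,8-dimethylundeca-6,9-dien-3-one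
Conditions: bis[(2-isopropyl-5-methylcyclohexyl)methyl]chloroborane (1,2-cis-2,5-trans, whichever enantiomer leads to 18; from menthone: Ph3P=CH2, then BH2Cl·SMe2), Et3N, Et2O, −78 → 0 °C; 17, −78 → −25 °C; H2O2, MeOH/pH 7 buffer, 0 °C
Reagents that add atoms: none
Why: Anti-selective boron aldol: the chloroborane/Et3N pair gives the (E)-enol borinate, whose chair transition state gives the 7,8-anti adduct, and the menthone-derived ligands select the si face of the enal (7S,8R); the minor mode is a separable diastereomer because 17 is enantiopure.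

**Step 11**
Reactants: 18 anti-aldol adduct
Product: 19 (4R,5S,6E,8S,9Z)-1-[(tert-butyldimethylsilyl)oxy]-4-{[(tert-butyldimethylsilyl)oxy]methyl}-6,8-dimethyl-5-[(triethylsilyl)oxy]undeca-6,9-dien-3-one
Conditions: TESOTf, 2,6-lutidine, CH2Cl2, −78 °C
Reagents that add atoms: triethylsilyl trifluoromethanesulfonate, CC[Si](CC)(CC)OS(=O)(=O)C(F)(F)F
Why: Low-temperature silylation blocks the C7 hydroxyl without retro-aldol or elimination; the triethylsilyl group is chosen because it later leaves easily from this hindered position.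

**Step 12**
Reactants: 19 triethylsilyl ether; 10 2-(2-ethyl-1,3-dithian-2-yl)acetaldehyde
Product: 20 (2S,3R,5R,6S,7E,9S,10Z)-3,5-bis{[(tert-butyldimethylsilyl)oxy]methyl}-1-(2-ethyl-1,3-dithian-2-yl)-2-hydroxy-7,9-dimethyl-6-[(triethylsilyl)oxy]dodeca-7,10-dien-4-one
Conditions: (+)-Ipc2BOTf (diisopinocampheylboron triflate from (−)-α-pinene, freshly prepared), i-Pr2NEt, CH2Cl2, −78 °C; 10, −78 → −20 °C; MeOH/pH 7 buffer (no peroxide)
Reagents that add atoms: none
Why: Paterson syn aldol: enolisation occurs only at the C10 methylene and gives the (Z)-enol borinate, the chair transition state gives the 10,11-syn adduct, and the Ipc ligands direct attack to the aldehyde re face (10R,11S), overriding the weak bias of the C8 centre on a (Z)-boron enolate.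

**Step 13**
Reactants: 20 dithiane aldol adduct
Product: 21 (5S,6R,8R,9S,10E,12S,13Z)-6,8-bis{[(tert-butyldimethylsilyl)oxy]methyl}-5-hydroxy-10,12-dimethyl-9-[(triethylsilyl)oxy]pentadeca-10,13-diene-3,7-dione
Conditions: MeI, CaCO3, MeCN/H2O 9:1, 45 °C
Reagents that add atoms: water, O
Why: Alkylative dithioketal hydrolysis releases the C13 ketone under neutral, non-oxidising conditions that leave both alkenes, the silyl ethers and the β-hydroxy ketone intact; sulfur must be gone before the epoxidation.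

**Step 14**
Reactants: 21 diene-dione
Product: 22 (5S,6R,8R,9S)-6,8-bis{[(tert-butyldimethylsilyl)oxy]methyl}-5-hydroxy-9-{(2S,3R)-2-methyl-3-[(2S,3Z)-pent-3-en-2-yl]oxiran-2-yl}-9-[(triethylsilyl)oxy]nonane-3,7-dione
Conditions: 1,2:4,5-di-O-isopropylidene-β-D-erythro-2,3-hexodiulo-2,6-pyranose (D-fructose-derived Shi ketone, 0.5–1 equiv), KHSO5 (as 2KHSO5·KHSO4·K2SO4), NaHCO3, Bu4NHSO4, MeCN/(MeO)2CH2–H2O, pH ≈ 8, 0 °C
Reagents that add atoms: potassium peroxymonosulfate, [K+].[O-]S(=O)(=O)OO
Why: Shi epoxidation: the chiral dioxirane attacks the electron-richer (E)-trisubstituted C5=C6 alkene through a spiro transition state on the face that gives the target epoxide (5R,6R in target descriptors; the C6 label reads S in 22 only because of the silyl ether), while the (Z)-disubstituted alkene is a poor substrate; reagent control is needed because hydroxyl-directed epoxidations would give the erythro, not the required threo, epoxy alcohol.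

**Step 15**
Reactants: 22 silylated epoxide
Product: 23 (5S,6R,8R,9S)-5,9-dihydroxy-6,8-bis(hydroxymethyl)-9-{(2R,3R)-2-methyl-3-[(2S,3Z)-pent-3-en-2-yl]oxiran-2-yl}nonane-3,7-dione (target, CNP0266199.1)
Conditions: HF·pyridine, pyridine, THF, 0 °C → rt; Me3SiOMe quench
Reagents that add atoms: none
Why: Pyridine-buffered HF removes the triethylsilyl and both primary tert-butyldimethylsilyl ethers in one operation under near-neutral conditions that should spare the trisubstituted epoxide and the elimination-prone β-hydroxy ketones; no stereocentre is touched.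

**Compound list**
1 | 2-(tert-butyldimethylsilyl)-1,3-dithiane | CC(C)(C)[Si](C)(C)C1SCCCS1 | starting material
2 | oxirane (ethylene oxide) | C1CO1 | starting material
3 | lithium 2-[2-(tert-butyldimethylsilyl)-1,3-dithian-2-yl]ethan-1-olate | [Li+].[O-]CCC1([Si](C)(C)C(C)(C)C)SCCCS1 | intermediate (not isolated)
4 | lithium 2-{2-[2-(tert-butyldimethylsilyloxy)ethyl]-1,3-dithian-2-yl}ethan-1-olate | [Li+].[O-]CCC1(CCO[Si](C)(C)C(C)(C)C)SCCCS1 | intermediate (not isolated)
5 | 2,2-bis[2-(tert-butyldimethylsilyloxy)ethyl]-1,3-dithiane | CC(C)(C)[Si](C)(C)OCCC1(CCO[Si](C)(C)C(C)(C)C)SCCCS1 | intermediate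
6 | 1,5-bis(tert-butyldimethylsilyloxy)pentan-3-one | CC(C)(C)[Si](C)(C)OCCC(=O)CCO[Si](C)(C)C(C)(C)C | intermediate
7 | 1,3-dithiane | C1CSCSC1 | starting material
8 | 2-ethyl-1,3-dithiane | CCC1SCCCS1 | intermediate (not isolated)
9 | 2-(2-ethyl-1,3-dithian-2-yl)ethan-1-ol | CCC1(CCO)SCCCS1 | intermediate
10 | 2-(2-ethyl-1,3-dithian-2-yl)acetaldehyde | CCC1(CC=O)SCCCS1 | intermediate
11 | methyl (R)-3-hydroxy-2-methylpropanoate | COC(=O)[C@H](C)CO | starting material
12 | methyl (R)-3-(tert-butyldimethylsilyloxy)-2-methylpropanoate | COC(=O)[C@H](C)CO[Si](C)(C)C(C)(C)C | intermediate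
13 | (R)-3-(tert-butyldimethylsilyloxy)-2-methylpropanal | O=C[C@H](C)CO[Si](C)(C)C(C)(C)C | intermediate
14 | tert-butyldimethyl{[(2S,3Z)-2-methylpent-3-en-1-yl]oxy}silane | C/C=C\[C@H](C)CO[Si](C)(C)C(C)(C)C | intermediate
15 | (2S,3Z)-2-methylpent-3-en-1-ol | C/C=C\[C@H](C)CO | intermediate
16 | (2S,3Z)-2-methylpent-3-enal | C/C=C\[C@H](C)C=O | intermediate (not isolated)
17 | (2E,4S,5Z)-2,4-dimethylhepta-2,5-dienal | C/C=C\[C@H](C)/C=C(\C)C=O | intermediate
18 | (4R,5S,6E,8S,9Z)-1-[(tert-butyldimethylsilyl)oxy]-4-{[(tert-butyldimethylsilyl)oxy]methyl}-5-hydroxy-6,8-dimethylundeca-6,9-dien-3-one | C/C=C\[C@H](C)/C=C(\C)[C@@H](O)[C@@H](CO[Si](C)(C)C(C)(C)C)C(=O)CCO[Si](C)(C)C(C)(C)C | intermediate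
19 | (4R,5S,6E,8S,9Z)-1-[(tert-butyldimethylsilyl)oxy]-4-{[(tert-butyldimethylsilyl)oxy]methyl}-6,8-dimethyl-5-[(triethylsilyl)oxy]undeca-6,9-dien-3-one | C/C=C\[C@H](C)/C=C(\C)[C@@H](O[Si](CC)(CC)CC)[C@@H](CO[Si](C)(C)C(C)(C)C)C(=O)CCO[Si](C)(C)C(C)(C)C | intermediate
20 | (2S,3R,5R,6S,7E,9S,10Z)-3,5-bis{[(tert-butyldimethylsilyl)oxy]methyl}-1-(2-ethyl-1,3-dithian-2-yl)-2-hydroxy-7,9-dimethyl-6-[(triethylsilyl)oxy]dodeca-7,10-dien-4-one | C/C=C\[C@H](C)/C=C(\C)[C@@H](O[Si](CC)(CC)CC)[C@@H](CO[Si](C)(C)C(C)(C)C)C(=O)[C@H](CO[Si](C)(C)C(C)(C)C)[C@@H](O)CC1(CC)SCCCS1 | intermediate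
21 | (5S,6R,8R,9S,10E,12S,13Z)-6,8-bis{[(tert-butyldimethylsilyl)oxy]methyl}-5-hydroxy-10,12-dimethyl-9-[(triethylsilyl)oxy]pentadeca-10,13-diene-3,7-dione | C/C=C\[C@H](C)/C=C(\C)[C@@H](O[Si](CC)(CC)CC)[C@@H](CO[Si](C)(C)C(C)(C)C)C(=O)[C@H](CO[Si](C)(C)C(C)(C)C)[C@@H](O)CC(=O)CC | intermediate
22 | (5S,6R,8R,9S)-6,8-bis{[(tert-butyldimethylsilyl)oxy]methyl}-5-hydroxy-9-{(2S,3R)-2-methyl-3-[(2S,3Z)-pent-3-en-2-yl]oxiran-2-yl}-9-[(triethylsilyl)oxy]nonane-3,7-dione | C/C=C\[C@H](C)[C@H]1O[C@]1(C)[C@@H](O[Si](CC)(CC)CC)[C@@H](CO[Si](C)(C)C(C)(C)C)C(=O)[C@H](CO[Si](C)(C)C(C)(C)C)[C@@H](O)CC(=O)CC | intermediate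
23 | (5S,6R,8R,9S)-5,9-dihydroxy-6,8-bis(hydroxymethyl)-9-{(2R,3R)-2-methyl-3-[(2S,3Z)-pent-3-en-2-yl]oxiran-2-yl}nonane-3,7-dione | C/C=C\[C@H](C)[C@H]1O[C@]1(C)[C@@H](O)[C@@H](CO)C(=O)[C@H](CO)[C@@H](O)CC(=O)CC | target

**Step count and risks**
Total: 15 steps. Longest linear sequence: 11 steps (11 → 23 through steps 5–15). The two chiral boron reagents are prepared off-route (two operations from menthone; one from (−)-α-pinene-derived Ipc2BH).

Step 14 is the most likely to fail. The unhindered (Z)-alkene may compete with the hindered, inductively deactivated C5=C6 alkene, and the β-hydroxy ketone is base-sensitive. The fallback sets out from 21 and comes back at 23. Compound 21 is first desilylated (HF·pyridine, pyridine, THF, 0 °C) to (5S,6R,8R,9S,10E,12S,13Z)-5,9-dihydroxy-6,8-bis(hydroxymethyl)-10,12-dimethylpentadeca-10,13-diene-3,7-dione F5. The same fructose-derived ketone/KHSO5 system is then applied to F5. The now free allylic C7 hydroxyl hydrogen-bonds the dioxirane and steers it to the neighbouring C5=C6 alkene, while the catalyst still chooses the face. The epoxide is then never exposed to HF.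

Step 10 is the second risk. The menthone-derived chloroborane is not commercial, and its selectivity with ketones is only moderate. The fallback sets out from 6 and 17 and comes back at 18. Achiral Cy2BCl/Et3N gives the anti adducts as a roughly 1:1 pair, 18 and (4S,5R,6E,8S,9Z)-1-[(tert-butyldimethylsilyl)oxy]-4-{[(tert-butyldimethylsilyl)oxy]methyl}-5-hydroxy-6,8-dimethylundeca-6,9-dien-3-one F3. A Sharpless kinetic resolution follows (Ti(OiPr)4, D-(−)-diisopropyl tartrate, t-BuOOH 0.6 equiv, 4 Å sieves, CH2Cl2, −20 °C). It rapidly epoxidises the (7R)-carbinol F3 to (4S,5R)-1-[(tert-butyldimethylsilyl)oxy]-4-{[(tert-butyldimethylsilyl)oxy]methyl}-5-hydroxy-5-{(2R,3R)-2-methyl-3-[(2S,3Z)-pent-3-en-2-yl]oxiran-2-yl}pentan-3-one F4. The slow-reacting (7S)-carbinol 18 is left and separated. Half of the dienal is lost.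

Step 1 is the third risk. It is a three-component, one-flask sequence with a gaseous epoxide, and it can suffer incomplete silyl migration or over-alkylation. The fallback sets out from 7 and 2 and comes back at 5; it keeps the acyl-anion logic but drops the relay. Compound 7 is lithiated (n-BuLi, THF, −30 °C) and opened onto 2 to give 2-(1,3-dithian-2-yl)ethan-1-ol F1. Silylation (TBSCl, imidazole) gives tert-butyl[2-(1,3-dithian-2-yl)ethoxy]dimethylsilane F2. A second lithiation (n-BuLi, THF, −20 °C), opening of 2 to alkoxide 4 and in situ capping with TBSCl gives 5.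

**Further compounds**
F1 | step 1 | 2-(1,3-dithian-2-yl)ethan-1-ol | OCCC1SCCCS1
F2 | step 1 | tert-butyl[2-(1,3-dithian-2-yl)ethoxy]dimethylsilane | CC(C)(C)[Si](C)(C)OCCC1SCCCS1
F3 | step 10 | (4S,5R,6E,8S,9Z)-1-[(tert-butyldimethylsilyl)oxy]-4-{[(tert-butyldimethylsilyl)oxy]methyl}-5-hydroxy-6,8-dimethylundeca-6,9-dien-3-one | C/C=C\[C@H](C)/C=C(\C)[C@H](O)[C@H](CO[Si](C)(C)C(C)(C)C)C(=O)CCO[Si](C)(C)C(C)(C)C
F4 | step 10 | (4S,5R)-1-[(tert-butyldimethylsilyl)oxy]-4-{[(tert-butyldimethylsilyl)oxy]methyl}-5-hydroxy-5-{(2R,3R)-2-methyl-3-[(2S,3Z)-pent-3-en-2-yl]oxiran-2-yl}pentan-3-one | C/C=C\[C@H](C)[C@H]1O[C@]1(C)[C@H](O)[C@H](CO[Si](C)(C)C(C)(C)C)C(=O)CCO[Si](C)(C)C(C)(C)C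
F5 | step 14 | (5S,6R,8R,9S,10E,12S,13Z)-5,9-dihydroxy-6,8-bis(hydroxymethyl)-10,12-dimethylpentadeca-10,13-diene-3,7-dione | C/C=C\[C@H](C)/C=C(\C)[C@@H](O)[C@@H](CO)C(=O)[C@H](CO)[C@@H](O)CC(=O)CC
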